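- A small charge of starting material, 0.10 M, meets 0.250 M of partner in green, amber and violet, so E = 2.50, the partner excess, partner charge over starting-material charge.

| flask | starting material | partner | temperature | remark | time |
|---|---|---|---|---|---|
| gamma | 0.050 M | 0.25 M | 35 °C | run made earlier |  |
| alpha | 0.20 M | 0.25 M | 46 °C | run made earlier |  |
| green | 0.10 M | 0.250 M |  | at 50 °C until 80 min, from then on at 30 °C | 6.0 h |
| amber | 0.10 M | 0.250 M | 30 °C |  | 6.0 h |
| violet | 0.10 M | 0.250 M | 50 °C |  | 6.0 h |

| run | time / h | target / % | side product / % |
|---|---|---|---|
| gamma | 0.500 | 0 | 1.3 |
| gamma | 0.667 | 0.8 | 1.4 |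
| gamma | 1.00 | 0 | 2.3 |
| gamma | 1.50 | 0 | 2.3 |
| gamma | 2.50 | 0.1 | 5.5 |
| gamma | 4.00 | 0.8 | 8.0 |
| gamma | 6.00 | 0.2 | 9.0 |
| alpha | 0.167 | 0 | 0.6 |
| alpha | 0.417 | 0 | 5.4 |
| alpha | 0.667 | 0.1 | 6.4 |
| alpha | 1.00 | 0.6 | 10.1 |
| alpha | 2.00 | 3.2 | 14.6 |
| alpha | 2.50 | 3.7 | 13.4 |

(readings scatter by 1 percentage point)

- in percentages every species weighs as the starting material in it: one homo dimer counts as two
- steps thought possible: starting material -> side product; intermediate B -> target; partner <-> dormant form; 2 starting material -> homo dimer; starting material + partner <-> intermediate A; partner + intermediate A <-> intermediate B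

1. the flask that comes out highest in share of target in all that became target or side product, or "all alike" when all lie within 1.5 percentage points (green / amber / violet / all alike)
2. share of target in all that became target or side product, green
3. share of target in all that became target or side product, amber
4. share of target in all that became target or side product, violet

- We call ρ the amount of target over the amount of side product, a selectivity factor.
- In the steps thought possible, side product needs no partner, but target needs two partners on its way, through intermediate A and intermediate B.
- So we follow partner. With temperature, time and starting-material charge fixed, with the intermediates in equilibrium with starting material and partner, and with free partner a fixed part of its charge, ρ goes as E squared.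
- First extreme: the intermediates never fill, ρ stays at zero, and the share of target is zero. The last readings of the gamma run lie near this, at a share of 2.17%, with a scatter of 1 percentage point on each reading.
- Second extreme: the intermediates are full from the start, and ρ holds its late value from the first minute, here as read at the temperature of the alpha run. In the alpha run, the gains between 1.00 h and 2.50 h read 0.939, a share of 48.4%, with a scatter of 1 point on each reading.
- The real flask lies between them. The running ρ of the alpha run reads 0.0594 at 1.00 h and 0.276 at 2.50 h, both lower than the late value, so the lag counts.
- Our reckoning uses the runs as rough yardsticks: their partner charge, 0.25 M, matches that of the new flasks, though their starting-material charge, temperature and time differ. We put violet near the last share read in the alpha run, 21.6%. We put amber near the last share read in the gamma run. We put green, hot for 80 min, near the share read in the alpha run at 1.00 h, 5.61%.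
- The forecast names violet too, but stands higher for green and violet than we do, with green 43%, amber 2% and violet 52%: “runs selectively to near-full conversion”.
- The flasks give green 5.59%, amber 3.83% and violet 15.7%, so violet is highest. At 6.00 h, violet still holds 15.1% as intermediate B beside 6.36% of target. At that time violet stands at ρ = 0.186 with E = 2.50.

    starting material → side product (k = 0.00392 /min, Ea = 111 kJ/mol)
    intermediate B → target (k = 0.00129 /min, Ea = 101 kJ/mol)
    partner ⇌ dormant form (K = 0.311, k = 0.00563 /min, Ea = 90.0 kJ/mol, ΔH = −28.0 kJ/mol)
    2 starting material → homo dimer (k = 0.0530 /M/min, Ea = 81.0 kJ/mol)
    starting material + partner ⇌ intermediate A (K = 0.950 /M, k = 0.0653 /M/min, Ea = 77.0 kJ/mol, ΔH = −35.0 kJ/mol)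
    partner + intermediate A ⇌ intermediate B (K = 170 /M, k = 0.115 /M/min, Ea = 85.0 kJ/mol, ΔH = −14.0 kJ/mol)
    (constants at 50 °C)

- The neighbour of violet with 0.42 M of partner has E = 4.20, at the same temperature, time and starting-material charge, so the square rule, taken as an estimate, gives ρ = 0.525, a share of 34.4%.
- That neighbour computes to 32.3%, with 12.8% of target and 26.8% of side product.

(The readings are calculated with made-up constants; the scatter is artificial.)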